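**Retrosynthetic overview**

- Feature: ring A of the luteolin half (C4a, C5, C6, C7, C8, C8a) is a phloroglucinol that carries the acyl carbon C4 on C4a and genkwanin C3 on C6, between 5-OH and 7-OH. This is the fold of a cinnamoyl-primed tetraketide that bears the genkwanin unit on its central methylene.
- Target ⇐ BCl3 unmasking ⇐ oxidative closure of luteolin ring C (O1–C2) from a 3'-flavonyl-2',4',6'-trihydroxychalcone.
- Chalcone ⇐ Claisen folding (luteolin C4a–C8a, ring A) of a 6-(cinnamoylmethyl)-4-hydroxy-2-pyranone that holds the genkwanin unit on pyranone C5.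
- Pyranone ⇐ methyl-dianion acylation with a cinnamic Weinreb amide ⇐ enol silane of the genkwanin-3-ylacetone plus malonyl dichloride ⇐ 3-iodoflavone (ICl cyclisation of an ynone), allylation, Wacker oxidation.
- Ring order: genkwanin ring C, the 2-pyranone (temporary), luteolin ring A, luteolin ring C.

Key step: step 10

Remark on the chemistry: the target has no stereocentre; carbinol 4 and flavanone 20 are racemic and their centres are destroyed later, and 1,3-dicarbonyl compounds are drawn in a single tautomeric form.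

Abbreviation: Fl = 2-[4-(benzyloxy)phenyl]-5,7-dimethoxy-4-oxo-4H-chromen-3-yl, the protected genkwanin-3-yl group. Benzyl ethers and a 5-O-methyl ether are used as protecting groups throughout.

**Route**

Step 1
Reactants: 1 2,4,6-trimethoxybenzaldehyde; 2 1-(benzyloxy)-4-ethynylbenzene
Product: 4 racemic 3-[4-(benzyloxy)phenyl]-1-(2,4,6-trimethoxyphenyl)prop-2-yn-1-ol, via lithium acetylide 3 (not isolated)
Conditions: n-BuLi, THF, −78 °C; then 1, −78 → 0 °C; H2O
Reagents that add atoms: none
Why: 1,2-addition of a lithium acetylide to an aryl aldehyde; the carbinol centre forms racemic and is removed in step 2.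

Step 2
Reactants: 4 racemic propargylic alcohol
Product: 5 3-[4-(benzyloxy)phenyl]-1-(2,4,6-trimethoxyphenyl)prop-2-yn-1-one
Conditions: MnO2 (activated, excess), CH2Cl2, rt
Reagents that add atoms: none
Why: MnO2 oxidation of a benzylic-propargylic alcohol under neutral conditions, which spares the acid-labile electron-rich carbinol and the benzyl ether.

Step 3
Reactants: 5 ynone
Product: 6 2-[4-(benzyloxy)phenyl]-3-iodo-5,7-dimethoxy-4H-chromen-4-one
Conditions: ICl (1.2 equiv), CH2Cl2, −78 °C → rt; aq Na2S2O3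
Reagents that add atoms: iodine monochloride, ClI
Why: Iodocyclisation of an o-methoxyaryl ynone: ICl activates the alkyne, an ortho methoxy oxygen closes 6-endo-dig and chloride removes its methyl group, leaving the other two methoxy groups at C5 and C7; the low temperature should keep ring iodination of the electron-rich arenes from competing.

Step 4
Reactants: 6 3-iodoflavone
Product: 7 3-allyl-2-[4-(benzyloxy)phenyl]-5,7-dimethoxy-4H-chromen-4-one
Conditions: allylSnBu3, Pd(PPh3)4 (5 mol %), toluene, 100 °C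
Reagents that add atoms: allyltributylstannane, C=CC[Sn](CCCC)(CCCC)CCCC
Why: Stille coupling of an α-iodoenone-type vinyl iodide with an allylstannane; oxidative addition at C3–I is easy and the neutral medium should keep the allyl double bond out of conjugation.

Step 5
Reactants: 7 3-allylflavone
Product: 8 2-[4-(benzyloxy)phenyl]-5,7-dimethoxy-3-(2-oxopropyl)-4H-chromen-4-one (Fl-CH2COCH3)
Conditions: PdCl2 (10 mol %), CuCl, O2 (1 atm), DMF/H2O 7:1, rt
Reagents that add atoms: water, O
Why: Tsuji–Wacker oxidation of a terminal allyl group gives the methyl ketone with Markovnikov selectivity; the carbonyl oxygen comes from water and O2 reoxidises palladium through CuCl.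

Step 6
Reactants: 8 flavonylacetone
Product: 9 2-[4-(benzyloxy)phenyl]-5,7-dimethoxy-3-[2-(trimethylsilyloxy)prop-1-enyl]-4H-chromen-4-one (E/Z mixture, geometry without consequence)
Conditions: TMSOTf, Et3N, CH2Cl2, 0 °C → rt; pentane extraction, no aqueous work-up
Reagents that add atoms: trimethylsilyl triflate, C[Si](C)(C)OS(=O)(=O)C(F)(F)F
Why: Soft enolisation–silylation under equilibrating conditions removes the more acidic proton of the CH2 flanked by chromone C3 and the carbonyl, so the conjugated, more substituted silyl enol ether should form.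

Step 7
Reactants: 9 silyl enol ether; 10 malonyl dichloride
Product: 12 5-Fl-4-hydroxy-6-methyl-2H-pyran-2-one, via 4-Fl-3,5-dioxohexanoyl chloride 11 (not isolated)
Conditions: 10 (1.1 equiv), Et2O/CH2Cl2, −78 °C → rt
Reagents that add atoms: none
Why: Pyranone annulation of a silyl enol ether with malonyl dichloride: C-acylation at the enol carbon with loss of Me3SiCl gives 11, and O-acylation of the enolised acetyl oxygen by the second acid chloride closes the lactone, so the enol silane fixes Fl on C5 and methyl on C6.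

Step 8
Reactants: 13 3,4-bis(benzyloxy)benzaldehyde; 14 diethyl {2-[methoxy(methyl)amino]-2-oxoethyl}phosphonate
Product: 15 (E)-3-[3,4-bis(benzyloxy)phenyl]-N-methoxy-N-methylprop-2-enamide
Conditions: NaH, THF, 0 °C → rt
Reagents that add atoms: none
Why: Horner–Wadsworth–Emmons olefination with a stabilised phosphonate, which should give the E-alkene.

Step 9
Reactants: 12 pyranone; 15 Weinreb amide
Product: 17 6-{(E)-4-[3,4-bis(benzyloxy)phenyl]-2-oxobut-3-enyl}-5-Fl-4-hydroxy-2H-pyran-2-one, via dilithio pyranone 16 (not isolated)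
Conditions: LDA (lithium diisopropylamide, 2.2 equiv), THF, −78 → −40 °C; then 15, −78 → −30 °C; 1 M HCl
Reagents that add atoms: none
Why: Dianion acylation of a 4-hydroxy-6-methyl-2-pyranone: LDA removes the OH proton and then a proton of the C6 methyl group (vinylogous to the lactone carbonyl), and the carbanion acylates the Weinreb amide, whose chelated tetrahedral adduct prevents over-addition and proton transfer and disfavours conjugate addition.

Step 10
Reactants: 17 pyranone-masked tetraketide
Product: 19 (E)-3-[3,4-bis(benzyloxy)phenyl]-1-(3-Fl-2,4,6-trihydroxyphenyl)prop-2-en-1-one, via triketo ester 18 (not isolated)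
Conditions: Mg(OMe)2 (excess), MeOH/THF, reflux; then cold 1 M HCl
Reagents that add atoms: none
Why: Methoxide opens the lactone of 17 at C2 to the methyl 3,5,7-trioxo ester 18, held as a magnesium polyenolate chelate; its C6 methylene, flanked by the C5 and C7 carbonyls, attacks the ester carbon C1, methoxide leaves and the cyclohexanetrione enolises to the phloroglucinol. The closest known reaction type is the Mg(OMe)2-induced conversion of 6-(2-oxoalkyl)-4-hydroxy-2-pyranones (masked 3,5,7-triketo acids) into acylphloroglucinols, a chalcone-synthase-type Claisen condensation. The ring (chain C1–C6, luteolin ring A with the new bond C4a–C8a) closes in the 6-exo-trig mode. No stereocentre is formed. The step needs Claisen closure to win over aldol closure of C2 onto the C7 carbonyl (the resorcylate, stilbene-synthase fold); magnesium chelation, which activates the ester and ties up the enolised diketone, and the low electrophilicity of the conjugated C7 carbonyl should secure it. Because Fl already sits on chain C4, it can only end up between two hydroxyl-bearing carbons, so the position of the interflavone bond is fixed by the chain; partial closure of 19 to flavanone on acidic work-up is without consequence, since step 11 converges.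

Step 11
Reactants: 19 chalcone
Product: 21 2-[3,4-bis(benzyloxy)phenyl]-6-Fl-5,7-dihydroxy-4H-chromen-4-one, via flavanone 20 (not isolated)
Conditions: I2 (0.1–0.2 equiv), DMSO, 120 °C
Reagents that add atoms: none
Why: Oxidative cyclisation of a 2'-hydroxychalcone with catalytic I2 in DMSO: oxa-Michael closure to flavanone 20 should go through the 6'-hydroxyl flanked only by H and not through the 2'-hydroxyl wedged between the acyl group and the bulky Fl group, and iodination–dehydroiodination (HI reoxidised by DMSO) then fixes the 6-linked flavone.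

Step 12
Reactants: 21 protected biflavone
Product: 22 target (CNP0200311.0)
Conditions: BCl3 (excess, 1 M in CH2Cl2), pentamethylbenzene, CH2Cl2, −78 → 0 °C; then MeOH, H2O
Reagents that add atoms: none
Why: Lewis-acid ether cleavage: BCl3 removes the three aryl benzyl ethers (benzyl cation trapped by pentamethylbenzene) and, through the six-membered chelate with the C4 carbonyl, the peri 5-methoxy group, whereas the unchelated 7-methoxy group should persist at or below 0 °C.

**Compound list**

1 | 2,4,6-trimethoxybenzaldehyde | COc1cc(OC)c(C=O)c(OC)c1 | starting material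
2 | 1-(benzyloxy)-4-ethynylbenzene | C#Cc1ccc(OCc2ccccc2)cc1 | starting material
3 | lithium [4-(benzyloxy)phenyl]acetylide | [Li]C#Cc1ccc(OCc2ccccc2)cc1 | intermediate
4 | 3-[4-(benzyloxy)phenyl]-1-(2,4,6-trimethoxyphenyl)prop-2-yn-1-ol (racemic) | COc1cc(OC)c(C(O)C#Cc2ccc(OCc3ccccc3)cc2)c(OC)c1 | intermediate
5 | 3-[4-(benzyloxy)phenyl]-1-(2,4,6-trimethoxyphenyl)prop-2-yn-1-one | COc1cc(OC)c(C(=O)C#Cc2ccc(OCc3ccccc3)cc2)c(OC)c1 | intermediate
6 | 2-[4-(benzyloxy)phenyl]-3-iodo-5,7-dimethoxy-4H-chromen-4-one | COc1cc(OC)c2c(=O)c(I)c(-c3ccc(OCc4ccccc4)cc3)oc2c1 | intermediate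
7 | 3-allyl-2-[4-(benzyloxy)phenyl]-5,7-dimethoxy-4H-chromen-4-one | COc1cc(OC)c2c(=O)c(CC=C)c(-c3ccc(OCc4ccccc4)cc3)oc2c1 | intermediate
8 | 2-[4-(benzyloxy)phenyl]-5,7-dimethoxy-3-(2-oxopropyl)-4H-chromen-4-one | COc1cc(OC)c2c(=O)c(CC(C)=O)c(-c3ccc(OCc4ccccc4)cc3)oc2c1 | intermediate
9 | 2-[4-(benzyloxy)phenyl]-5,7-dimethoxy-3-[2-(trimethylsilyloxy)prop-1-enyl]-4H-chromen-4-one (E/Z mixture) | COc1cc(OC)c2c(=O)c(C=C(C)O[Si](C)(C)C)c(-c3ccc(OCc4ccccc4)cc3)oc2c1 | intermediate
10 | malonyl dichloride | O=C(Cl)CC(=O)Cl | starting material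
11 | 4-Fl-3,5-dioxohexanoyl chloride | COc1cc(OC)c2c(=O)c(C(C(C)=O)C(=O)CC(=O)Cl)c(-c3ccc(OCc4ccccc4)cc3)oc2c1 | intermediate
12 | 5-Fl-4-hydroxy-6-methyl-2H-pyran-2-one | COc1cc(OC)c2c(=O)c(-c3c(O)cc(=O)oc3C)c(-c3ccc(OCc4ccccc4)cc3)oc2c1 | intermediate
13 | 3,4-bis(benzyloxy)benzaldehyde | O=Cc1ccc(OCc2ccccc2)c(OCc2ccccc2)c1 | starting material
14 | diethyl {2-[methoxy(methyl)amino]-2-oxoethyl}phosphonate | CCOP(=O)(CC(=O)N(C)OC)OCC | starting material
15 | (E)-3-[3,4-bis(benzyloxy)phenyl]-N-methoxy-N-methylprop-2-enamide | CON(C)C(=O)/C=C/c1ccc(OCc2ccccc2)c(OCc2ccccc2)c1 | intermediate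
16 | dilithio derivative of 12 (lithium 4-olate, 6-lithiomethyl) | COc1cc(OC)c2c(=O)c(-c3c(O[Li])cc(=O)oc3C[Li])c(-c3ccc(OCc4ccccc4)cc3)oc2c1 | intermediate
17 | 6-{(E)-4-[3,4-bis(benzyloxy)phenyl]-2-oxobut-3-enyl}-5-Fl-4-hydroxy-2H-pyran-2-one | COc1cc(OC)c2c(=O)c(-c3c(O)cc(=O)oc3CC(=O)/C=C/c3ccc(OCc4ccccc4)c(OCc4ccccc4)c3)c(-c3ccc(OCc4ccccc4)cc3)oc2c1 | intermediate
18 | methyl (E)-9-[3,4-bis(benzyloxy)phenyl]-4-Fl-3,5,7-trioxonon-8-enoate | COC(=O)CC(=O)C(c1c(-c2ccc(OCc3ccccc3)cc2)oc2cc(OC)cc(OC)c2c1=O)C(=O)CC(=O)/C=C/c1ccc(OCc2ccccc2)c(OCc2ccccc2)c1 | intermediate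
19 | (E)-3-[3,4-bis(benzyloxy)phenyl]-1-(3-Fl-2,4,6-trihydroxyphenyl)prop-2-en-1-one | COc1cc(OC)c2c(=O)c(-c3c(O)cc(O)c(C(=O)/C=C/c4ccc(OCc5ccccc5)c(OCc5ccccc5)c4)c3O)c(-c3ccc(OCc4ccccc4)cc3)oc2c1 | intermediate
20 | 2-[3,4-bis(benzyloxy)phenyl]-6-Fl-5,7-dihydroxychroman-4-one (racemic) | COc1cc(OC)c2c(=O)c(-c3c(O)cc4OC(c5ccc(OCc6ccccc6)c(OCc6ccccc6)c5)CC(=O)c4c3O)c(-c3ccc(OCc4ccccc4)cc3)oc2c1 | intermediate
21 | 2-[3,4-bis(benzyloxy)phenyl]-6-Fl-5,7-dihydroxy-4H-chromen-4-one | COc1cc(OC)c2c(=O)c(-c3c(O)cc4oc(-c5ccc(OCc6ccccc6)c(OCc6ccccc6)c5)cc(=O)c4c3O)c(-c3ccc(OCc4ccccc4)cc3)oc2c1 | intermediate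
22 | CNP0200311.0 | COc1cc(O)c2c(=O)c(-c3c(O)cc4oc(-c5ccc(O)c(O)c5)cc(=O)c4c3O)c(-c3ccc(O)cc3)oc2c1 | target

**Step count**

Total steps: 12. Longest linear sequence: 11 steps (steps 1–7 and 9–12); step 8 is the side branch.

**Steps most likely to fail**

1. Step 10. The opened triketo ester may close in the aldol sense (C2 onto the C7 carbonyl, resorcylate fold), the cinnamoyl enone may be consumed by conjugate addition of methoxide or of a chain enolate, or the ester may relactonise. Fallback, setting out from 12 and coming back at 19: the enone is taken out of the folding step. The dianion of 12 (as in step 9) is acylated with N-methoxy-N-methylacetamide to give 6-(2-oxopropyl)-5-Fl-4-hydroxy-2H-pyran-2-one F1. This plain acetonyl pyranone, the classical substrate of the Claisen mode, is folded with Mg(OMe)2 in MeOH to 1-(3-Fl-2,4,6-trihydroxyphenyl)ethanone F2. MOMCl and i-Pr2NEt protect the two accessible hydroxyls to give the 4,6-bis(methoxymethyl) ether F3, with the hindered chelated 2-hydroxyl left free. Claisen–Schmidt condensation with aldehyde 13 (KOH, EtOH) gives the bis(methoxymethyl) chalcone F4, and HCl in MeOH removes the acetals to return chalcone 19.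

2. Step 7. Silylation may occur on the methyl side, C-acylation at the crowded Fl-bearing carbon may be slow, and HCl may desilylate 9 or drive the acetonyl ketone and flavone C2 (a masked 1,4-dicarbonyl) toward a furan. Fallback, setting out from 7 and coming back at 12, with Fl placed on the chain carbon from the start. Lemieux–Johnson cleavage of 7 (OsO4 cat., NaIO4, 2,6-lutidine, dioxane/H2O) gives 2-Fl-acetaldehyde F5, and Pinnick oxidation (NaClO2, NaH2PO4, 2-methyl-2-butene) gives 2-Fl-acetic acid F6. Activation with 1,1'-carbonyldiimidazole and chain extension with magnesium methyl malonate Mg(O2CCH2CO2Me)2 give methyl 4-Fl-3-oxobutanoate F7. Its dianion (NaH, then n-BuLi, THF) is acetylated at the γ-carbon with N-methoxy-N-methylacetamide to give methyl 4-Fl-3,5-dioxohexanoate F8, which DBU in refluxing toluene lactonises to pyranone 12.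

3. Step 11. Ring closure may go through the hindered 2'-hydroxyl and give the 8-linked flavone, and the free phloroglucinol ring may be iodinated. Fallback, setting out from 19 and coming back at 22, by thermodynamic equilibration instead of kinetic selection. The 8-linked isomer, 2-[3,4-bis(benzyloxy)phenyl]-8-Fl-5,7-dihydroxy-4H-chromen-4-one F9, is deprotected with BCl3 and pentamethylbenzene as in step 12 to the target's 8-linked isomer F10. Heating F10 in aqueous HCl/AcOH should effect a Wessely–Moser rearrangement: luteolin ring C opens to the 1,3-diketone and recloses through the other ortho hydroxyl, interconverting the 8- and 6-linked isomers. Target 22 is separated and F10 is resubmitted; the genkwanin half is degenerate under this rearrangement and its 7-methoxy group is stable to hot HCl.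

**Further compounds**

F1 | step 10 | 6-(2-oxopropyl)-5-Fl-4-hydroxy-2H-pyran-2-one | COc1cc(OC)c2c(=O)c(-c3c(O)cc(=O)oc3CC(C)=O)c(-c3ccc(OCc4ccccc4)cc3)oc2c1
F2 | step 10 | 1-(3-Fl-2,4,6-trihydroxyphenyl)ethanone | COc1cc(OC)c2c(=O)c(-c3c(O)cc(O)c(C(C)=O)c3O)c(-c3ccc(OCc4ccccc4)cc3)oc2c1
F3 | step 10 | 1-[3-Fl-2-hydroxy-4,6-bis(methoxymethoxy)phenyl]ethanone | COc1cc(OC)c2c(=O)c(-c3c(OCOC)cc(OCOC)c(C(C)=O)c3O)c(-c3ccc(OCc4ccccc4)cc3)oc2c1
F4 | step 10 | (E)-3-[3,4-bis(benzyloxy)phenyl]-1-[3-Fl-2-hydroxy-4,6-bis(methoxymethoxy)phenyl]prop-2-en-1-one | COc1cc(OC)c2c(=O)c(-c3c(OCOC)cc(OCOC)c(C(=O)/C=C/c4ccc(OCc5ccccc5)c(OCc5ccccc5)c4)c3O)c(-c3ccc(OCc4ccccc4)cc3)oc2c1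
F5 | step 7 | 2-Fl-acetaldehyde | COc1cc(OC)c2c(=O)c(CC=O)c(-c3ccc(OCc4ccccc4)cc3)oc2c1
F6 | step 7 | 2-Fl-acetic acid | COc1cc(OC)c2c(=O)c(CC(=O)O)c(-c3ccc(OCc4ccccc4)cc3)oc2c1
F7 | step 7 | methyl 4-Fl-3-oxobutanoate | COC(=O)CC(=O)Cc1c(-c2ccc(OCc3ccccc3)cc2)oc2cc(OC)cc(OC)c2c1=O
F8 | step 7 | methyl 4-Fl-3,5-dioxohexanoate | COC(=O)CC(=O)C(C(C)=O)c1c(-c2ccc(OCc3ccccc3)cc2)oc2cc(OC)cc(OC)c2c1=O
F9 | step 11 | 2-[3,4-bis(benzyloxy)phenyl]-8-Fl-5,7-dihydroxy-4H-chromen-4-one | COc1cc(OC)c2c(=O)c(-c3c(O)cc(O)c4c(=O)cc(-c5ccc(OCc6ccccc6)c(OCc6ccccc6)c5)oc34)c(-c3ccc(OCc4ccccc4)cc3)oc2c1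
F10 | step 11 | 8-linked isomer of the target | COc1cc(O)c2c(=O)c(-c3c(O)cc(O)c4c(=O)cc(-c5ccc(O)c(O)c5)oc34)c(-c3ccc(O)cc3)oc2c1
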